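Ring B is disconnected across C1'–C6' and C2'–C3' to 3-methoxyfuran and an alkyne on C2 of ring C. The feature used is the C3' hydroxyl beside the C4' methoxyl of ring B. A Diels–Alder reaction places the furan oxygen on C3' and C6' and the furan methoxy on C4', closing the carbocycle in one operation. Acid then cleaves the bridge at C6' and leaves the phenol unprotected. The precursor is 2-ethynyl-3,7,8-trimethoxychromone, reached in four steps from 1,2,3-trimethoxybenzene. Because its alkyne is activated only vinylogously by the C4 carbonyl, the cycloaddition is run with catalytic ZnI2, which binds the C4 carbonyl/C3 methoxy site.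

Key step: step 5

Assumption: adduct 10 is made and used as the racemate, since both bridgehead centres are removed in step 6 and the target is achiral.

Step 1
Reactants: 1 1,2,3-trimethoxybenzene; 2 methoxyacetyl chloride
Product: 4 1-(2-hydroxy-3,4-dimethoxyphenyl)-2-methoxyethan-1-one, via 2-methoxy-1-(2,3,4-trimethoxyphenyl)ethan-1-one 3 (not isolated)
Conditions: AlCl3 (2.5 equiv), CH2Cl2, 0 °C → rt; aq. HCl work-up
Reagents that add atoms: none
Why: Friedel–Crafts acylation should occur at C4 of the electron-rich arene, and the aluminium chelate between the new carbonyl and the flanking ortho methoxy should then lose chloromethane, so that only that ether is cleaved, as is established for 1,2,3-trimethoxybenzene and acyl chlorides.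

Step 2
Reactants: 4 1-(2-hydroxy-3,4-dimethoxyphenyl)-2-methoxyethan-1-one
Product: 6 3,7,8-trimethoxy-2-methyl-4H-chromen-4-one, via 2,3-dimethoxy-6-(methoxyacetyl)phenyl acetate 5 (not isolated)
Conditions: Ac2O (excess), NaOAc (3 equiv), 170–180 °C
Reagents that add atoms: acetic anhydride, CC(=O)OC(C)=O
Why: Kostanecki–Robinson chromone synthesis (O-acetylation, acyl transfer to the α-carbon, cyclodehydration) should proceed cleanly because the α-methoxy group occupies C3 and rules out a 3-acetyl by-product.

Step 3
Reactants: 6 3,7,8-trimethoxy-2-methyl-4H-chromen-4-one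
Product: 7 3,7,8-trimethoxy-4-oxo-4H-chromene-2-carbaldehyde
Conditions: SeO2 (1.5 equiv), xylene, 140 °C
Reagents that add atoms: selenium dioxide, O=[Se]=O
Why: Riley oxidation should convert the 2-methyl group, which is vinylogously activated by the C4 carbonyl, into the aldehyde, as is known for 2-methylchromones.

Step 4
Reactants: 7 3,7,8-trimethoxy-4-oxo-4H-chromene-2-carbaldehyde
Product: 8 2-ethynyl-3,7,8-trimethoxy-4H-chromen-4-one
Conditions: dimethyl (1-diazo-2-oxopropyl)phosphonate (1.3 equiv), K2CO3 (2 equiv), MeOH/THF, 0 °C → rt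
Reagents that add atoms: dimethyl (1-diazo-2-oxopropyl)phosphonate, COP(=O)(OC)C(=[N+]=[N-])C(C)=O
Why: Seyferth–Gilbert homologation in its Ohira–Bestmann form should turn the non-enolisable aldehyde into the terminal alkyne under carbonate/methanol conditions that the chromone should tolerate if kept cold and short.

Step 5
Reactants: 8 2-ethynyl-3,7,8-trimethoxy-4H-chromen-4-one; 9 3-methoxyfuran
Product: 10 rac-3,7,8-trimethoxy-2-[(1S,4S)-5-methoxy-7-oxabicyclo[2.2.1]hepta-2,5-dien-2-yl]-4H-chromen-4-one
Conditions: 9 (5 equiv), ZnI2 (20 mol%), CH2Cl2, 0 °C → rt; Et3N quench, Et3N-deactivated silica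
Reagents that add atoms: none
Why: Normal-electron-demand Diels–Alder reaction, concerted but asynchronous: the HOMO of furan 9 adds across the alkyne of 8, whose LUMO is lowered by conjugation through C2=C3 to the C4 carbonyl and further by ZnI2 bound at the C4 carbonyl/C3 methoxy site. The closest known reaction type is the zinc- or aluminium-halide-assisted cycloaddition of furans with propiolates and ynones to 7-oxanorbornadienes. The six-membered carbocycle of ring B closes by intermolecular [4+2] addition, furan C2 and C5 bonding suprafacially to C2' and C1' of the alkyne. The two bridgehead stereocentres arise together from that suprafacial addition to the planar furan, so only the cis-bridged (1S,4S)/(1R,4R) pair can form, as a racemate because nothing differentiates the two faces. The step needs regioselectivity (furan C2 to the alkyne terminus) and site selectivity for the alkyne: the first follows from the largest HOMO coefficient at furan C2, the enol-ether β-carbon, meeting the largest LUMO coefficient at the remote alkyne carbon, and the second from the tetrasubstituted, donor-substituted C2=C3 bond of ring C being a poor dienophile.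

Step 6
Reactants: 10 rac-3,7,8-trimethoxy-2-[(1S,4S)-5-methoxy-7-oxabicyclo[2.2.1]hepta-2,5-dien-2-yl]-4H-chromen-4-one
Product: 11 diplotrin B, 2-(3-hydroxy-4-methoxyphenyl)-3,7,8-trimethoxy-4H-chromen-4-one
Conditions: TFA (0.2 equiv), anhydrous CH2Cl2, 0 °C → rt
Reagents that add atoms: none
Why: Acid-catalysed isomerisation of a 7-oxanorbornadiene to a phenol: protonation of the bridge oxygen, heterolysis of the C6'–O bond to the arenium ion stabilised by the C4' methoxy, and loss of the C3' proton should give the 3'-hydroxy-4'-methoxy ring and erase both stereocentres.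

Compound list
1 | 1,2,3-trimethoxybenzene | COc1cccc(OC)c1OC | starting material
2 | methoxyacetyl chloride | COCC(=O)Cl | starting material
3 | 2-methoxy-1-(2,3,4-trimethoxyphenyl)ethan-1-one | COCC(=O)c1ccc(OC)c(OC)c1OC | intermediate (not isolated)
4 | 1-(2-hydroxy-3,4-dimethoxyphenyl)-2-methoxyethan-1-one | COCC(=O)c1ccc(OC)c(OC)c1O | intermediate
5 | 2,3-dimethoxy-6-(methoxyacetyl)phenyl acetate | COCC(=O)c1ccc(OC)c(OC)c1OC(C)=O | intermediate (not isolated)
6 | 3,7,8-trimethoxy-2-methyl-4H-chromen-4-one | Cc1oc2c(OC)c(OC)ccc2c(=O)c1OC | intermediate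
7 | 3,7,8-trimethoxy-4-oxo-4H-chromene-2-carbaldehyde | O=Cc1oc2c(OC)c(OC)ccc2c(=O)c1OC | intermediate
8 | 2-ethynyl-3,7,8-trimethoxy-4H-chromen-4-one | C#Cc1oc2c(OC)c(OC)ccc2c(=O)c1OC | intermediate
9 | 3-methoxyfuran | COc1ccoc1 | starting material
10 | rac-3,7,8-trimethoxy-2-[(1S,4S)-5-methoxy-7-oxabicyclo[2.2.1]hepta-2,5-dien-2-yl]-4H-chromen-4-one (racemate; one enantiomer drawn) | COC1=C[C@@H]2O[C@H]1C=C2c1oc2c(OC)c(OC)ccc2c(=O)c1OC | intermediate
11 | diplotrin B, 2-(3-hydroxy-4-methoxyphenyl)-3,7,8-trimethoxy-4H-chromen-4-one | COc1ccc(-c2oc3c(OC)c(OC)ccc3c(=O)c2OC)cc1O | target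

Total step count: 6
Longest linear sequence: 6 steps (1 → 4 → 6 → 7 → 8 → 10 → 11)

Steps most likely to fail

1. Step 5. The cycloaddition may be too slow, because the alkyne is polarised only through the vinylogous carbonyl. Zinc-promoted oligomerisation of the diene, or open-chain conjugate alkenylation of the furan without ring closure, could then take over. The fallback builds ring B from a preformed benzoic acid; it sets out from 4 and rejoins the route at 11. Compound 4 is esterified with 3-(benzyloxy)-4-methoxybenzoic acid (EDC·HCl, DMAP, CH2Cl2) to 2,3-dimethoxy-6-(methoxyacetyl)phenyl 3-(benzyloxy)-4-methoxybenzoate F1. A Baker–Venkataraman acyl shift (KOH, pyridine, 50 °C) should give 1-[3-(benzyloxy)-4-methoxyphenyl]-3-(2-hydroxy-3,4-dimethoxyphenyl)-2-methoxypropane-1,3-dione F2. Cyclodehydration (cat. H2SO4, AcOH, 100 °C) should give 2-[3-(benzyloxy)-4-methoxyphenyl]-3,7,8-trimethoxy-4H-chromen-4-one F3. Hydrogenolysis (H2, Pd/C, EtOAc) then removes the benzyl group and delivers 11.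

2. Step 4. Base-mediated conjugate addition of methanol to the newly formed enyne, or opening of the pyranone ring by methoxide, may erode the homologation. The fallback brings the alkyne in already formed and silyl-capped; it sets out from 4 and rejoins at 8. Esterification of 4 with 3-[tri(propan-2-yl)silyl]prop-2-ynoic acid (EDC·HCl, DMAP, CH2Cl2) gives 2,3-dimethoxy-6-(methoxyacetyl)phenyl 3-[tri(propan-2-yl)silyl]prop-2-ynoate F4. A Baker–Venkataraman shift (LiHMDS, THF, −78 → 0 °C) should give 1-(2-hydroxy-3,4-dimethoxyphenyl)-2-methoxy-5-[tri(propan-2-yl)silyl]pent-4-yne-1,3-dione F5. Cyclodehydration (TsOH, toluene, 80 °C) should give 3,7,8-trimethoxy-2-{[tri(propan-2-yl)silyl]ethynyl}-4H-chromen-4-one F6, the bulky silyl group shielding the alkyne from attack by the enol oxygen. Buffered desilylation (TBAF, AcOH, THF, 0 °C) frees the terminal alkyne 8.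

3. Step 3. Over-oxidation of the aldehyde to the carboxylic acid, or stalling at partial conversion with selenium-containing by-products, may lower the throughput. The fallback replaces the direct oxidation by enamine formation and oxidative cleavage; it sets out from 6 and rejoins at 7. Condensation of the acidic 2-methyl group with N,N-dimethylformamide dimethyl acetal (DMF, 110 °C) should give (E)-2-[2-(dimethylamino)ethenyl]-3,7,8-trimethoxy-4H-chromen-4-one F7. Its enamine double bond is cleaved with NaIO4 (THF/H2O, rt) to 7.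

Further compounds
F1 | step 5 | 2,3-dimethoxy-6-(methoxyacetyl)phenyl 3-(benzyloxy)-4-methoxybenzoate | COCC(=O)c1ccc(OC)c(OC)c1OC(=O)c1ccc(OC)c(OCc2ccccc2)c1
F2 | step 5 | 1-[3-(benzyloxy)-4-methoxyphenyl]-3-(2-hydroxy-3,4-dimethoxyphenyl)-2-methoxypropane-1,3-dione (racemic, enolisable C2) | COC(C(=O)c1ccc(OC)c(OC)c1O)C(=O)c1ccc(OC)c(OCc2ccccc2)c1
F3 | step 5 | 2-[3-(benzyloxy)-4-methoxyphenyl]-3,7,8-trimethoxy-4H-chromen-4-one | COc1ccc(-c2oc3c(OC)c(OC)ccc3c(=O)c2OC)cc1OCc1ccccc1
F4 | step 4 | 2,3-dimethoxy-6-(methoxyacetyl)phenyl 3-[tri(propan-2-yl)silyl]prop-2-ynoate | COCC(=O)c1ccc(OC)c(OC)c1OC(=O)C#C[Si](C(C)C)(C(C)C)C(C)C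
F5 | step 4 | 1-(2-hydroxy-3,4-dimethoxyphenyl)-2-methoxy-5-[tri(propan-2-yl)silyl]pent-4-yne-1,3-dione (racemic, enolisable C2) | COC(C(=O)c1ccc(OC)c(OC)c1O)C(=O)C#C[Si](C(C)C)(C(C)C)C(C)C
F6 | step 4 | 3,7,8-trimethoxy-2-{[tri(propan-2-yl)silyl]ethynyl}-4H-chromen-4-one | COc1c(C#C[Si](C(C)C)(C(C)C)C(C)C)oc2c(OC)c(OC)ccc2c1=O
F7 | step 3 | (E)-2-[2-(dimethylamino)ethenyl]-3,7,8-trimethoxy-4H-chromen-4-one | CN(C)/C=C/c1oc2c(OC)c(OC)ccc2c(=O)c1OC
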